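**Plan**

- Retrosynthetic cuts (flavanone numbering): the ester groups on oxygen; the C6–C(quaternary) bond of the 2-methylbut-3-en-2-yl group (back to an O5 prenyl ether); the C4–C4a aryl ketone bond; the O1–C2 benzylic ether bond; the two C–O bonds at C2/C3 (back to an E-cinnamate).
- Forward order: ring B enters as a 4-hydroxycinnamate; the alkene becomes a trans-glycidate; ring A is attached through O1; ring C is closed last by acylation of ring A at C4a; the C5 side chain is then moved from O5 to C6.
- Stereochemistry: one catalyst-controlled epoxidation sets both centres. The benzylic carbon is inverted once by SN2 opening and the carbinol carbon is carried through unchanged, which gives the trans (2R,3R) pair.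
- Enabling feature: ring A carries oxygen at C5, C7 and C8a. Before C4–C4a exists, the O1-bound ring is a 3,5-dioxygenated phenyl ether whose two carbons ortho to O1 (later C4a and C8) are equivalent, so ring closure has one possible outcome.

Key step: step 6

Assumption: 3,5-bis(benzyloxy)phenol is bought rather than made, and the mirror-image (L-fructose-derived) Shi diacetate ketone, a known catalyst reachable from L-sorbose, is not counted as a route step.

**Route**

Step 1
Reactants: 1 4-hydroxycinnamic acid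
Product: 3 2,2,2-trichloroethyl (E)-3-[4-(pivaloyloxy)phenyl]prop-2-enoate, via mixed pivalic cinnamic anhydride 2 (not isolated)
Conditions: PivCl (2.1 equiv), Et3N, THF, 0 °C; then Cl3CCH2OH, DMAP (cat.), rt
Reagents that add atoms: pivaloyl chloride, CC(C)(C)C(=O)Cl; 2,2,2-trichloroethanol, OCC(Cl)(Cl)Cl
Why: Pivaloyl chloride acylates the phenol and turns the acid into the mixed anhydride 2, which DMAP-catalysed alcoholysis should open at the less hindered cinnamoyl carbonyl (mixed-anhydride esterification); the trichloroethyl ester is chosen because it has no second alkene and is later removed reductively without acid or base.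

Step 2
Reactants: 3 2,2,2-trichloroethyl (E)-3-[4-(pivaloyloxy)phenyl]prop-2-enoate
Product: 4 2,2,2-trichloroethyl (2R,3S)-3-[4-(pivaloyloxy)phenyl]oxirane-2-carboxylate (trans)
Conditions: L-fructose-derived Shi diacetate ketone (30 mol%), KHSO5 (as Oxone), NaHCO3, Bu4NHSO4 (cat.), MeCN/aq. Na2EDTA, 0 °C
Reagents that add atoms: potassium peroxymonosulfate, [K+].[O-]S(=O)(=O)OO
Why: Shi asymmetric epoxidation with the ketone variant developed for E-enoates transfers oxygen from the chiral dioxirane to one alkene face in a stereospecific syn manner (trans product), and since the D-fructose-derived diacetate ketone is known to give (2S,3R)-glycidates from E-cinnamates, its mirror image should set both centres as (2R,3S).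

Step 3
Reactants: 4 2,2,2-trichloroethyl (2R,3S)-3-[4-(pivaloyloxy)phenyl]oxirane-2-carboxylate; 5 3,5-bis(benzyloxy)phenol
Product: 6 2,2,2-trichloroethyl (2R,3R)-3-[3,5-bis(benzyloxy)phenoxy]-2-hydroxy-3-[4-(pivaloyloxy)phenyl]propanoate
Conditions: 5 (1.3 equiv), Cs2CO3 (0.2 equiv), DMF, rt to 40 °C
Reagents that add atoms: none
Why: Base-catalysed opening of a trans-3-arylglycidic ester by a phenol should occur by SN2 attack of the phenoxide at the benzylic C3 anti to the leaving oxygen, inverting C3 to R while C2 is untouched; the acyloxy-substituted aryl ring disfavours benzylic ionisation, and catalytic base with excess phenol limits pivaloyl transfer.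

Step 4
Reactants: 6 2,2,2-trichloroethyl (2R,3R)-3-[3,5-bis(benzyloxy)phenoxy]-2-hydroxy-3-[4-(pivaloyloxy)phenyl]propanoate
Product: 7 2,2,2-trichloroethyl (2R,3R)-2-acetoxy-3-[3,5-bis(benzyloxy)phenoxy]-3-[4-(pivaloyloxy)phenyl]propanoate
Conditions: Ac2O, pyridine, CH2Cl2, 0 °C to rt
Reagents that add atoms: acetic anhydride, CC(=O)OC(C)=O
Why: Pyridine-mediated O-acetylation of the secondary alcohol does not involve either stereocentre, and the weak base avoids β-elimination of the aryloxy group.

Step 5
Reactants: 7 2,2,2-trichloroethyl (2R,3R)-2-acetoxy-3-[3,5-bis(benzyloxy)phenoxy]-3-[4-(pivaloyloxy)phenyl]propanoate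
Product: 8 (2R,3R)-2-acetoxy-3-[3,5-bis(benzyloxy)phenoxy]-3-[4-(pivaloyloxy)phenyl]propanoic acid
Conditions: Zn dust, AcOH/THF, rt
Reagents that add atoms: none
Why: Reductive cleavage of the trichloroethyl ester by zinc (C–Cl insertion, then β-elimination to 1,1-dichloroethene) should free the acid while leaving the acetate, pivalate, benzyl ethers and benzylic aryl ether intact and without epimerising C2.

Step 6
Reactants: 8 (2R,3R)-2-acetoxy-3-[3,5-bis(benzyloxy)phenoxy]-3-[4-(pivaloyloxy)phenyl]propanoic acid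
Product: 10 (2R,3R)-5,7-bis(benzyloxy)-4-oxo-2-[4-(pivaloyloxy)phenyl]chroman-3-yl acetate, via acyl trifluoroacetate 9 (not isolated)
Conditions: (CF3CO)2O (2 equiv), CH2Cl2, 0 °C to rt
Reagents that add atoms: none
Why: Trifluoroacetic anhydride converts the acid into the acyl trifluoroacetate 9, whose activated acyl carbon is attacked by the ring carbon ortho to the ether oxygen and para to a benzyloxy group, and proton loss from the σ-complex restores the arene and leaves the C4 ketone. The closest known reaction is the anhydride-mediated intramolecular Friedel–Crafts acylation of 3-aryloxypropanoic acids to chroman-4-ones, which needs no strong acid when the aryl ether is a 3,5-dialkoxyphenyl ether. Ring C closes in a 6-exo-trig mode, the arene carbon adding to the trigonal acyl carbon whose C=O stays outside the new ring. No stereocentre is formed; both existing centres come from the glycidate, no bond to them is broken, and the base-free medium should prevent ketene formation or enolisation next to the acyl group. Regioselectivity needs no control, because the two carbons ortho to O1 are equivalent and the third activated carbon, para to O1, cannot reach the tethered acyl group. The selectivity that matters is acylation against acid-induced ionisation of the benzylic C–O bond, and this is secured by the 4-pivaloyloxy group (a far weaker donor than an alkoxy group) and the two electron-withdrawing groups on the adjacent carbon, while the triply oxygenated ring reacts at low temperature.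

Step 7
Reactants: 10 (2R,3R)-5,7-bis(benzyloxy)-4-oxo-2-[4-(pivaloyloxy)phenyl]chroman-3-yl acetate
Product: 11 (2R,3R)-5,7-dihydroxy-4-oxo-2-[4-(pivaloyloxy)phenyl]chroman-3-yl acetate
Conditions: H2 (1 atm), 10% Pd/C, EtOAc/THF, rt
Reagents that add atoms: none
Why: Catalytic hydrogenolysis of the two aryl benzyl ethers is routine in the flavanone series, where the C2–O1 bond, the aryl ketone and the esters survive, and it is done here before any alkene is present.

Step 8
Reactants: 11 (2R,3R)-5,7-dihydroxy-4-oxo-2-[4-(pivaloyloxy)phenyl]chroman-3-yl acetate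
Product: 12 (2R,3R)-5-hydroxy-4-oxo-2-[4-(pivaloyloxy)phenyl]chromane-3,7-diyl diacetate
Conditions: Ac2O (1.05 equiv), pyridine, CH2Cl2, 0 °C
Reagents that add atoms: acetic anhydride, CC(=O)OC(C)=O
Why: Selective acylation should take the more acidic, unhindered 7-OH, because the 5-OH is held in a hydrogen bond to the C4 carbonyl and reacts much more slowly, as is usual for 5,7-dihydroxyflavanones.

Step 9
Reactants: 12 (2R,3R)-5-hydroxy-4-oxo-2-[4-(pivaloyloxy)phenyl]chromane-3,7-diyl diacetate; 13 3-methylbut-2-en-1-ol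
Product: 14 (2R,3R)-5-[(3-methylbut-2-en-1-yl)oxy]-4-oxo-2-[4-(pivaloyloxy)phenyl]chromane-3,7-diyl diacetate
Conditions: PPh3, DIAD, THF, 0 °C to rt
Reagents that add atoms: none
Why: Mitsunobu etherification of the chelated 5-OH with a primary allylic alcohol runs under neutral conditions and by SN2 at the primary carbon (unrearranged prenyl ether), whereas base and a prenyl halide would risk opening ring C through the C3 enolate.

Step 10
Reactants: 14 (2R,3R)-5-[(3-methylbut-2-en-1-yl)oxy]-4-oxo-2-[4-(pivaloyloxy)phenyl]chromane-3,7-diyl diacetate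
Product: 16 (2R,3R)-5-hydroxy-6-(2-methylbut-3-en-2-yl)-4-oxo-2-[4-(pivaloyloxy)phenyl]chromane-3,7-diyl diacetate, via C6 dienone 15 (not isolated)
Conditions: Eu(fod)3 (10 mol%), CHCl3, 35–40 °C
Reagents that add atoms: none
Why: In this Eu(fod)3-catalysed aromatic Claisen rearrangement the Lewis acid binds the C4 carbonyl and O5, the [3,3] shift delivers the allyl unit with allylic transposition to the only free ortho carbon C6 (dienone 15), and enolisation gives the phenol; the low temperature is meant to stop the sequence before a Cope shift moves the group to C8, and the ring C stereocentres are remote.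

Step 11
Reactants: 16 (2R,3R)-5-hydroxy-6-(2-methylbut-3-en-2-yl)-4-oxo-2-[4-(pivaloyloxy)phenyl]chromane-3,7-diyl diacetate
Product: 17 (2R,3R)-3,5,7-trihydroxy-2-(4-hydroxyphenyl)-6-(2-methylbut-3-en-2-yl)chroman-4-one (CNP0527000.1)
Conditions: K2CO3 (3 equiv), MeOH, 0 °C to rt, argon; aq. NH4Cl work-up
Reagents that add atoms: none
Why: Base-mediated methanolysis (transesterification) should remove both acetates and the aryl pivalate; the 7-phenolate formed first deactivates the C4 carbonyl towards C3 enolisation and ring opening, and the trans (2R,3R) arrangement is the thermodynamically preferred one.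

**Compound list**

1 | 4-hydroxycinnamic acid | OC(=O)/C=C/c1ccc(O)cc1 | starting material
2 | (E)-3-[4-(pivaloyloxy)phenyl]prop-2-enoic pivalic anhydride | CC(C)(C)C(=O)OC(=O)/C=C/c1ccc(OC(=O)C(C)(C)C)cc1 | intermediate
3 | 2,2,2-trichloroethyl (E)-3-[4-(pivaloyloxy)phenyl]prop-2-enoate | ClC(Cl)(Cl)COC(=O)/C=C/c1ccc(OC(=O)C(C)(C)C)cc1 | intermediate
4 | 2,2,2-trichloroethyl (2R,3S)-3-[4-(pivaloyloxy)phenyl]oxirane-2-carboxylate | ClC(Cl)(Cl)COC(=O)[C@@H]1O[C@H]1c1ccc(OC(=O)C(C)(C)C)cc1 | intermediate
5 | 3,5-bis(benzyloxy)phenol | Oc1cc(OCc2ccccc2)cc(OCc2ccccc2)c1 | starting material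
6 | 2,2,2-trichloroethyl (2R,3R)-3-[3,5-bis(benzyloxy)phenoxy]-2-hydroxy-3-[4-(pivaloyloxy)phenyl]propanoate | ClC(Cl)(Cl)COC(=O)[C@H](O)[C@@H](c1ccc(OC(=O)C(C)(C)C)cc1)Oc1cc(OCc2ccccc2)cc(OCc2ccccc2)c1 | intermediate
7 | 2,2,2-trichloroethyl (2R,3R)-2-acetoxy-3-[3,5-bis(benzyloxy)phenoxy]-3-[4-(pivaloyloxy)phenyl]propanoate | ClC(Cl)(Cl)COC(=O)[C@H](OC(C)=O)[C@@H](c1ccc(OC(=O)C(C)(C)C)cc1)Oc1cc(OCc2ccccc2)cc(OCc2ccccc2)c1 | intermediate
8 | (2R,3R)-2-acetoxy-3-[3,5-bis(benzyloxy)phenoxy]-3-[4-(pivaloyloxy)phenyl]propanoic acid | OC(=O)[C@H](OC(C)=O)[C@@H](c1ccc(OC(=O)C(C)(C)C)cc1)Oc1cc(OCc2ccccc2)cc(OCc2ccccc2)c1 | intermediate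
9 | mixed anhydride of acid 8 with trifluoroacetic acid | FC(F)(F)C(=O)OC(=O)[C@H](OC(C)=O)[C@@H](c1ccc(OC(=O)C(C)(C)C)cc1)Oc1cc(OCc2ccccc2)cc(OCc2ccccc2)c1 | intermediate
10 | (2R,3R)-5,7-bis(benzyloxy)-4-oxo-2-[4-(pivaloyloxy)phenyl]chroman-3-yl acetate | c1ccccc1COc1cc(OCc3ccccc3)cc2c1C(=O)[C@H](OC(C)=O)[C@@H](c1ccc(OC(=O)C(C)(C)C)cc1)O2 | intermediate
11 | (2R,3R)-5,7-dihydroxy-4-oxo-2-[4-(pivaloyloxy)phenyl]chroman-3-yl acetate | Oc1cc(O)cc2c1C(=O)[C@H](OC(C)=O)[C@@H](c1ccc(OC(=O)C(C)(C)C)cc1)O2 | intermediate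
12 | (2R,3R)-5-hydroxy-4-oxo-2-[4-(pivaloyloxy)phenyl]chromane-3,7-diyl diacetate | Oc1cc(OC(C)=O)cc2c1C(=O)[C@H](OC(C)=O)[C@@H](c1ccc(OC(=O)C(C)(C)C)cc1)O2 | intermediate
13 | 3-methylbut-2-en-1-ol (prenol) | CC(C)=CCO | starting material
14 | (2R,3R)-5-[(3-methylbut-2-en-1-yl)oxy]-4-oxo-2-[4-(pivaloyloxy)phenyl]chromane-3,7-diyl diacetate | CC(C)=CCOc1cc(OC(C)=O)cc2c1C(=O)[C@H](OC(C)=O)[C@@H](c1ccc(OC(=O)C(C)(C)C)cc1)O2 | intermediate
15 | C6 dienone tautomer of 16 (5-oxo, sp3 C6 bearing H and the 2-methylbut-3-en-2-yl group, C6 configuration undefined) | C=CC(C)(C)C1C(OC(C)=O)=CC2=C(C1=O)C(=O)[C@H](OC(C)=O)[C@@H](c1ccc(OC(=O)C(C)(C)C)cc1)O2 | intermediate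
16 | (2R,3R)-5-hydroxy-6-(2-methylbut-3-en-2-yl)-4-oxo-2-[4-(pivaloyloxy)phenyl]chromane-3,7-diyl diacetate | C=CC(C)(C)c1c(OC(C)=O)cc2c(c1O)C(=O)[C@H](OC(C)=O)[C@@H](c1ccc(OC(=O)C(C)(C)C)cc1)O2 | intermediate
17 | (2R,3R)-3,5,7-trihydroxy-2-(4-hydroxyphenyl)-6-(2-methylbut-3-en-2-yl)chroman-4-one | C=CC(C)(C)c1c(O)cc2c(c1O)C(=O)[C@H](O)[C@@H](c1ccc(O)cc1)O2 | target

**Totals**

Total steps: 11. Longest linear sequence: 11 steps (1 to 17).

**Steps most likely to fail**

Step 3. The phenoxide may attack C2 or the activated ester carbonyl instead of the benzylic carbon, the pivaloyl group may be transferred to the phenoxide, or partial ionisation at the benzylic carbon may erode the inversion. The fallback sets out from 4 and returns at 8. The ester of 4 is reduced with NaBH4 (THF/MeOH, 0 °C) to the epoxy alcohol [(2S,3S)-3-[4-(pivaloyloxy)phenyl]oxiran-2-yl]methanol F1, which belongs to the trans-3-aryl-2,3-epoxy alcohol class, where phenoxide attack at the benzylic carbon with inversion is well established and no carbonyl competes. Opening with 5 (Cs2CO3 cat., DMF, 60 °C) should give (2S,3R)-3-[3,5-bis(benzyloxy)phenoxy]-3-[4-(pivaloyloxy)phenyl]propane-1,2-diol F2. The primary alcohol is then oxidised selectively with TEMPO (cat.) and PhI(OAc)2 in MeCN/H2O to (2R,3R)-3-[3,5-bis(benzyloxy)phenoxy]-2-hydroxy-3-[4-(pivaloyloxy)phenyl]propanoic acid F3, and acetylation (Ac2O, pyridine) leads to 8.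

Step 10. The allyl unit may migrate onward from C6 to C8 by a Cope shift through the dienone tautomer, giving the 8-prenyl isomer. The fallback sets out from 14 and returns at 17. The ether is rearranged thermally in Ac2O with NaOAc at about 130 °C, so that the phenol is acetylated as soon as the dienone enolises. The trapped product, (2R,3R)-6-(2-methylbut-3-en-2-yl)-4-oxo-2-[4-(pivaloyloxy)phenyl]chromane-3,5,7-triyl triacetate F5, cannot return to the dienone and so cannot undergo the Cope shift. Methanolysis under the conditions of step 11 then removes all four esters to give 17.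

Step 6. The trifluoroacetic acid released may ionise the benzylic C–O bond (loss of the phenol or epimerisation at the benzylic carbon), or the anhydride may C-trifluoroacetylate the electron-rich ring. The fallback sets out from 8 and returns at 10. The acid is converted with (COCl)2 and catalytic DMF (CH2Cl2, 0 °C) into (2R,3R)-2-acetoxy-3-[3,5-bis(benzyloxy)phenoxy]-3-[4-(pivaloyloxy)phenyl]propanoyl chloride F4, and the ring is closed by a Lewis-acid Friedel–Crafts acylation with SnCl4 in CH2Cl2 at −78 °C, which avoids both the protic acid and the competing acylating agent.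

**Further compounds**

F1 | step 3 | [(2S,3S)-3-[4-(pivaloyloxy)phenyl]oxiran-2-yl]methanol | OC[C@@H]1O[C@H]1c1ccc(OC(=O)C(C)(C)C)cc1
F2 | step 3 | (2S,3R)-3-[3,5-bis(benzyloxy)phenoxy]-3-[4-(pivaloyloxy)phenyl]propane-1,2-diol | OC[C@H](O)[C@@H](c1ccc(OC(=O)C(C)(C)C)cc1)Oc1cc(OCc2ccccc2)cc(OCc2ccccc2)c1
F3 | step 3 | (2R,3R)-3-[3,5-bis(benzyloxy)phenoxy]-2-hydroxy-3-[4-(pivaloyloxy)phenyl]propanoic acid | OC(=O)[C@H](O)[C@@H](c1ccc(OC(=O)C(C)(C)C)cc1)Oc1cc(OCc2ccccc2)cc(OCc2ccccc2)c1
F4 | step 6 | (2R,3R)-2-acetoxy-3-[3,5-bis(benzyloxy)phenoxy]-3-[4-(pivaloyloxy)phenyl]propanoyl chloride | ClC(=O)[C@H](OC(C)=O)[C@@H](c1ccc(OC(=O)C(C)(C)C)cc1)Oc1cc(OCc2ccccc2)cc(OCc2ccccc2)c1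
F5 | step 10 | (2R,3R)-6-(2-methylbut-3-en-2-yl)-4-oxo-2-[4-(pivaloyloxy)phenyl]chromane-3,5,7-triyl triacetate | C=CC(C)(C)c1c(OC(C)=O)cc2c(c1OC(C)=O)C(=O)[C@H](OC(C)=O)[C@@H](c1ccc(OC(=O)C(C)(C)C)cc1)O2
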